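Compound numbers 1–19 refer to the route below; the target is 19.

## The problem

The target is a biflavonol joined through a diaryl ether. Unit 1 is a 3,5-dihydroxy-7-methoxyflavone whose ring B carries a 3'-hydroxyl and a 4'-oxygen; that oxygen is also the 4'-oxygen of the 3'-methoxy ring B of unit 2, a 3,5,7-trihydroxyflavone. There is no stereocentre, so the task is one of connectivity and chemoselectivity: two similar but different chromone halves must be built on either side of an ether whose two rings differ only in OH versus OMe next to the bridging oxygen. Six hydroxyls must end free while two methyl ethers stay, which excludes any late demethylation and calls for one family of protecting groups (benzyl ethers) that leaves at the end under neutral conditions. Both pyranones open in hot aqueous alkali and a 5-benzyloxy group peri to the C4 carbonyl is acid-labile, so once the first chromone exists the second ring closure must run close to neutrality. Each C3 hydroxyl sits on an enol carbon; on 5,7-dioxygenated A rings the classical oxidative chalcone-to-flavonol cyclisation is known to divert to aurones, so the C3 oxygen is better added after the pyranone is in place. The feature that opens the key step is the C2=C3 bond of unit 1: C2 bears O1 and ring B, C3 lies next to the C4 ketone, so C2 maps onto the carbonyl carbon of an aryl ester (ring B acid on the ring A phenol) and C3 onto a phenacyl ylide carbon. The ring B acid in question is a 3-hydroxy-4-aryloxybenzoic acid and the other ether ring is a vanillin unit, so the ether maps onto two commercial arenes of different carbonyl oxidation level.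

## Retrosynthesis

**Benzyl ethers.** The four O–benzyl bonds of 18 are cut last, which takes 19 back to a compound whose only free hydroxyls are the two at C3. Hydrogenolysis is neutral, spares the aryl methyl ethers and the diaryl ether, and frees the air-sensitive polyphenol only in the final flask.

**Both C3–O bonds.** The two C3 hydroxyls of 18 are cut together, via bis-epoxide 17, back to bis-flavone 16. Installing them one at a time would ask an electrophilic oxidant to tell an unsubstituted C2=C3 from a 3-alkoxy-substituted one. Keeping both pyranones at the flavone level until this point removes that question, because both double bonds are then meant to react. It also avoids the aurone-prone oxidative chalcone cyclisation on the 5,7-dioxygenated ring of unit 2. The forward reaction must epoxidise two electron-poor enol ethers without attacking benzylic C–H bonds.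

**C2=C3 of unit 1 (key cut).** Cutting this double bond of 16 gives 15, in which C2 is an ester carbonyl and C3 a keto-stabilised ylide carbon. The neighbouring cut, O1–C2 by Baker–Venkataraman rearrangement and cyclodehydration, uses the same ester but needs strong base and then acid in the presence of the finished unit 2 flavone and the peri benzyl ether. The Wittig closure needs only heat. The precursor is simpler by one ring, and O1 is already in place as the ester oxygen.

**Ester C–O bond.** Cutting the aryl ester of 15 gives phenolic ylide 13 and acid chloride 14. This is the convergent junction: all of unit 2 and the diaryl ether arrive in 14, all of ring A of unit 1 and the phosphorus in 13. The forward acylation must occur at the phenol oxygen and not at the ylide carbon.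

**C–P and C–Br bonds of the ring A piece.** Ylide 13 goes back through phosphonium bromide 12 to α-bromoketone 11, then to monobenzyl ether 10 and to commercial 2,6-dihydroxy-4-methoxyacetophenone 9. The symmetric diol 9 already holds the 5-O/7-OMe pattern, so one mono-benzylation differentiates the two hydroxyls. Placing phosphorus on this small fragment keeps halogenation away from the electron-rich rings of unit 2.

**Pyranone of unit 2.** Acid chloride 14 comes from acid 8, whose O1–C2 bond is cut to give 2'-hydroxychalcone 7. The enone Cα=Cβ bond of 7 is cut to aldehyde 4 and acetophenone 6, the latter from commercial 2,4,6-trihydroxyacetophenone 5. The chalcone route is chosen here because the ring B carbon of unit 2 comes from vanillin at the aldehyde level, and no other chromone is yet present that base could harm. The condensation medium also cleaves the benzyl ester of 4, so the acid needed for 14 is released without a separate step.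

**Diaryl ether.** The aryl C–O bond of 4 is cut to vanillin 3 and fluoroarene 2, the dibenzyl derivative of commercial 4-fluoro-3-hydroxybenzoic acid 1. Having one ring at the aldehyde level and the other at the acid level is what lets two different A rings be attached without statistical mixtures. The forward reaction is a nucleophilic aromatic substitution para to an ester, the least activated step of the plan.

## Roads not taken

**Alternative 1:** ring B of unit 1 is built from acyclic pieces. The aryloxyacetone 1-(4-bromo-2-methoxyphenoxy)propan-2-one (A1) adds through its aryloxy-bearing carbon to ethyl 2-oxobut-3-enoate (A2). Aldol condensation of its methyl group onto the keto ester carbonyl then gives the cyclohexenone ethyl 4-(4-bromo-2-methoxyphenoxy)-3-oxocyclohex-1-ene-1-carboxylate (A3), which is dehydrogenated to ethyl 4-(4-bromo-2-methoxyphenoxy)-3-hydroxybenzoate (A4).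
- Merit: the ether oxygen is attached to an sp3 carbon by simple phenoxide alkylation, so no weakly activated aromatic substitution is needed. In this one respect it is better than the chosen plan.
- Weak points: enamine or enolate formation from A1 must occur at the more hindered aryloxy-bearing carbon for the Michael step and at the methyl for the aldol step. A2 polymerises readily. A3 can aromatise by losing the aryloxide (β-elimination, then tautomerisation to a 3-hydroxybenzoate), which would destroy the very bond the strategy carries.
- Step economy: A4 still needs benzylation and conversion of the bromide into a formyl group before it matches 4, and neither chromone has been started.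
- Comparison: the chosen plan reaches 4 in two steps from 1 and holds a copper-catalysed ether coupling in reserve.

**Alternative 2:** ring C of unit 2 is closed at C3–C4 by an intramolecular crossed benzoin reaction of the dialdehyde 2-[1-[4-(4-bromo-2-benzyloxyphenoxy)-3-methoxyphenyl]-2-oxoethoxy]-4,6-bis(benzyloxy)benzaldehyde (A5) under a triazolium-derived carbene. The product is the 3-hydroxychroman-4-one A6.
- Merit: the C3 oxygen of unit 2 arrives with the ring closure, under mild organocatalysis. In this respect it is better than the chosen plan, which must oxidise C3 afterwards.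
- Weak points: the acyl anion must form at the hindered, electron-rich 2,6-dioxygenated aryl aldehyde and add to the aliphatic one. The reverse pairing gives the isomeric 4-hydroxychroman-3-one. The α-aryl-α-aryloxy aldehyde in A5 is highly enolisable, prone to aryloxide loss and long to make.
- Step economy: A6 needs a further C2–C3 dehydrogenation, which erases whatever stereocontrol the catalyst provided, and the bromide must still be raised to a carboxyl group before unit 1 can be started.
- Comparison: the chosen plan oxidises both C3 positions in one operation on 16, by a reaction type well known for 5-O-protected flavones, and its precursors are one or two steps from commercial arenes.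

**Alternative 3:** ring A of unit 1 is built by benzannulation. The pyranone diazoketone A7 undergoes Wolff rearrangement to a vinylketene, which adds methoxyacetylene (A8). Ring opening of the cyclobutenone and 6π closure form C8a–C8, C8–C7, C6–C5 and C5–C4a and give the 3-O-benzyl-5-hydroxy-7-methoxyflavone A9.
- Merit: the 5-OH/7-OMe pattern arises already differentiated and the C3 oxygen of unit 1 is present from the start, so unit 1 needs neither selective benzylation nor C3 oxidation. On these two points it is better than the chosen plan.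
- Weak points: A7 is a fully substituted 4-pyranone that needs several steps, among them arylation with the whole ring B ether and a diazoketone synthesis. 4-Pyranones have photochemistry of their own that competes with a photochemical Wolff step. A8 is volatile and unstable.
- Step economy: unit 2 must still be built afterwards from the dioxolane of A9, where the aurone problem returns.
- Comparison: ring A with the correct oxygen pattern is commercial as 9, so the chosen plan needs no ring synthesis at that point. It pays with one mono-benzylation and a share of a single double oxidation.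

Key step: step 11

Remark on the chemistry: dimethyldioxirane is taken as a freshly prepared acetone solution and counted as a reagent. Compound 15 enters the key step as the neutral ylide, the conjugate base of the corresponding phosphonium bromide.

## Route

Step 1
Reactants: 1 4-fluoro-3-hydroxybenzoic acid
Product: 2 benzyl 3-(benzyloxy)-4-fluorobenzoate
Conditions: BnBr (2.3 equiv), K2CO3, DMF, 60 °C
Reagents that add atoms: benzyl bromide, BrCc1ccccc1
Why: Williamson O-alkylation of the phenoxide and the carboxylate in one operation; the fluoride is inert to carbonate under these conditions.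

Step 2
Reactants: 2 benzyl 3-(benzyloxy)-4-fluorobenzoate; 3 vanillin
Product: 4 benzyl 3-(benzyloxy)-4-(4-formyl-2-methoxyphenoxy)benzoate
Conditions: Cs2CO3, DMSO, 120 °C
Reagents that add atoms: none
Why: Nucleophilic aromatic substitution (addition–elimination): the vanillin phenoxide displaces fluoride para to the ester, which stabilises the Meisenheimer intermediate; the cesium counter-ion and dry DMSO compensate for the modest activation.

Step 3
Reactants: 5 2,4,6-trihydroxyacetophenone
Product: 6 1-[2,4-bis(benzyloxy)-6-hydroxyphenyl]ethan-1-one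
Conditions: BnBr (2.1 equiv), K2CO3, DMF, rt
Reagents that add atoms: benzyl bromide, BrCc1ccccc1
Why: Williamson etherification; after two alkylations the remaining hydroxyl is held by a hydrogen bond to the acetyl oxygen and reacts much more slowly, so the dibenzyl ether should predominate.

Step 4
Reactants: 4 benzyl 3-(benzyloxy)-4-(4-formyl-2-methoxyphenoxy)benzoate; 6 1-[2,4-bis(benzyloxy)-6-hydroxyphenyl]ethan-1-one
Product: 7 (E)-3-(benzyloxy)-4-[4-[3-[2,4-bis(benzyloxy)-6-hydroxyphenyl]-3-oxoprop-1-en-1-yl]-2-methoxyphenoxy]benzoic acid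
Conditions: KOH (aq., excess), EtOH/THF, rt to 40 °C; then aq. HCl
Reagents that add atoms: potassium hydroxide, [K+].[OH-]
Why: Claisen–Schmidt condensation: the methyl ketone enolate adds to the aldehyde and E1cB dehydration gives the thermodynamically favoured E enone; the excess hydroxide also saponifies the benzyl ester, so the free acid is obtained on acidification.

Step 5
Reactants: 7 (E)-3-(benzyloxy)-4-[4-[3-[2,4-bis(benzyloxy)-6-hydroxyphenyl]-3-oxoprop-1-en-1-yl]-2-methoxyphenoxy]benzoic acid
Product: 8 3-(benzyloxy)-4-[4-[5,7-bis(benzyloxy)-4-oxo-4H-chromen-2-yl]-2-methoxyphenoxy]benzoic acid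
Conditions: I2 (10 mol%), DMSO, 120 °C
Reagents that add atoms: none
Why: Iodine-catalysed oxidative cyclisation of a 2'-hydroxychalcone: oxa-Michael closure, α-iodination and loss of HI give the flavone while DMSO reoxidises HI; catalytic iodine keeps the acid level low enough for the benzyl ethers.

Step 6
Reactants: 9 2,6-dihydroxy-4-methoxyacetophenone
Product: 10 1-[2-(benzyloxy)-6-hydroxy-4-methoxyphenyl]ethan-1-one
Conditions: BnBr (1.05 equiv), K2CO3, acetone, reflux
Reagents that add atoms: benzyl bromide, BrCc1ccccc1
Why: Williamson mono-etherification of a symmetric diol; once one oxygen is alkylated the other is locked in the hydrogen bond to the ketone, which should limit bis-alkylation.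

Step 7
Reactants: 10 1-[2-(benzyloxy)-6-hydroxy-4-methoxyphenyl]ethan-1-one
Product: 11 1-[2-(benzyloxy)-6-hydroxy-4-methoxyphenyl]-2-bromoethan-1-one
Conditions: CuBr2 (2.1 equiv), EtOAc/CHCl3, reflux
Reagents that add atoms: copper dibromide, [Cu+2].[Br-].[Br-]
Why: Selective α-bromination of an aryl methyl ketone with copper dibromide, which brominates through the copper-bound enol and is the standard way to avoid nuclear bromination of hydroxyacetophenones; the product is used at once.

Step 8
Reactants: 11 1-[2-(benzyloxy)-6-hydroxy-4-methoxyphenyl]-2-bromoethan-1-one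
Product: 13 1-[2-(benzyloxy)-6-hydroxy-4-methoxyphenyl]-2-(triphenyl-λ5-phosphanylidene)ethan-1-one, via phosphonium bromide 12 (not isolated)
Conditions: PPh3, CH2Cl2, rt; then aq. Na2CO3
Reagents that add atoms: triphenylphosphine, c1ccc(cc1)P(c1ccccc1)c1ccccc1
Why: SN2 quaternisation of the phenacyl bromide by the phosphine under neutral conditions outruns phenoxide closure to the coumaranone; carbonate then deprotonates the acidic phenacylphosphonium CH2 to give the keto-stabilised ylide, which tolerates water.

Step 9
Reactants: 8 3-(benzyloxy)-4-[4-[5,7-bis(benzyloxy)-4-oxo-4H-chromen-2-yl]-2-methoxyphenoxy]benzoic acid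
Product: 14 3-(benzyloxy)-4-[4-[5,7-bis(benzyloxy)-4-oxo-4H-chromen-2-yl]-2-methoxyphenoxy]benzoyl chloride
Conditions: 1-chloro-N,N,2-trimethylprop-1-en-1-amine (1.2 equiv), CH2Cl2, 0 °C to rt; used crude
Reagents that add atoms: 1-chloro-N,N,2-trimethylprop-1-en-1-amine, CC(C)=C(Cl)N(C)C
Why: Acid chloride formation with an α-chloroenamine under neutral conditions, chosen over oxalyl chloride so that the nucleophilic pyranone carbonyl is not converted into a chloropyrylium salt.

Step 10
Reactants: 14 3-(benzyloxy)-4-[4-[5,7-bis(benzyloxy)-4-oxo-4H-chromen-2-yl]-2-methoxyphenoxy]benzoyl chloride; 13 1-[2-(benzyloxy)-6-hydroxy-4-methoxyphenyl]-2-(triphenyl-λ5-phosphanylidene)ethan-1-one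
Product: 15 3-(benzyloxy)-5-methoxy-2-[(triphenyl-λ5-phosphanylidene)acetyl]phenyl 3-(benzyloxy)-4-[4-[5,7-bis(benzyloxy)-4-oxo-4H-chromen-2-yl]-2-methoxyphenoxy]benzoate
Conditions: pyridine (3 equiv), CH2Cl2, 0 °C to rt; aqueous work-up, crude used directly
Reagents that add atoms: none
Why: O-acylation of the phenolic ylide by an aroyl chloride with pyridine as base, the known first stage of chromone synthesis from (2-hydroxybenzoyl)methylene phosphoranes; any aroyl group that first lands on the enolate oxygen is an activated acyl donor held next to the phenol and should be relayed to it.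

Step 11
Reactants: 15 3-(benzyloxy)-5-methoxy-2-[(triphenyl-λ5-phosphanylidene)acetyl]phenyl 3-(benzyloxy)-4-[4-[5,7-bis(benzyloxy)-4-oxo-4H-chromen-2-yl]-2-methoxyphenoxy]benzoate
Product: 16 5-(benzyloxy)-2-[3-(benzyloxy)-4-[4-[5,7-bis(benzyloxy)-4-oxo-4H-chromen-2-yl]-2-methoxyphenoxy]phenyl]-7-methoxy-4H-chromen-4-one
Conditions: toluene, 110 °C
Reagents that add atoms: none
Why: Intramolecular Wittig olefination of an ester carbonyl: on heating, the ylide carbon of 15 adds to the neighbouring aryl ester carbonyl, the alkoxide closes onto phosphorus and the oxaphosphetane collapses with loss of Ph3P=O to give the C2=C3 bond. The closest known reaction type is the chromone and flavone synthesis from O-acylated (2-hydroxybenzoyl)methylene triphenylphosphoranes. Ring C of unit 1 closes as a six-membered ring by attack of C3 on the exocyclic ester C=O (6-exo-trig), with O1 already present as the ester oxygen; the product is aromatic, so the elimination is irreversible. No stereocentre is formed. The selectivity needed is olefination instead of net acyl transfer to carbon by expulsion of the ring A phenoxide from the tetrahedral intermediate; the phenol released in that way stays ortho to the resulting diacyl ylide and can re-enter the same intermediate, whereas phosphine oxide loss cannot be reversed, so material should drain to 16. An aryl ester is the most electrophilic ester type and the ortho relationship holds the ylide within reach, which is what lets a stabilised ylide attack an ester at all. The medium is neutral and aprotic, so the unit 2 flavone, the four benzyl ethers and the diaryl ether are not at risk.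

Step 12
Reactants: 16 5-(benzyloxy)-2-[3-(benzyloxy)-4-[4-[5,7-bis(benzyloxy)-4-oxo-4H-chromen-2-yl]-2-methoxyphenoxy]phenyl]-7-methoxy-4H-chromen-4-one
Product: 18 5-(benzyloxy)-2-[3-(benzyloxy)-4-[4-[5,7-bis(benzyloxy)-3-hydroxy-4-oxo-4H-chromen-2-yl]-2-methoxyphenoxy]phenyl]-3-hydroxy-7-methoxy-4H-chromen-4-one, via bis-epoxide 17 (not isolated)
Conditions: DMDO (excess, acetone solution), CH2Cl2, 0 °C to rt; concentrate; then pTsOH·H2O (cat.), CH2Cl2, rt
Reagents that add atoms: dimethyldioxirane, CC1(C)OO1
Why: Dioxirane epoxidation of both flavone C2=C3 bonds, which is known for flavones whose 5-oxygen is protected, followed by acid-catalysed opening of each 2,3-epoxide at C2 (oxocarbenium stabilised by O1 and ring B) and loss of H3 to give the 3-hydroxyflavone; because both double bonds are meant to react, no selectivity between the two units is required.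

Step 13
Reactants: 18 5-(benzyloxy)-2-[3-(benzyloxy)-4-[4-[5,7-bis(benzyloxy)-3-hydroxy-4-oxo-4H-chromen-2-yl]-2-methoxyphenoxy]phenyl]-3-hydroxy-7-methoxy-4H-chromen-4-one
Product: 19 3,5-dihydroxy-2-[3-hydroxy-4-[2-methoxy-4-(3,5,7-trihydroxy-4-oxo-4H-chromen-2-yl)phenoxy]phenyl]-7-methoxy-4H-chromen-4-one (target)
Conditions: H2 (1 atm), 10% Pd/C, THF/MeOH, rt
Reagents that add atoms: none
Why: Catalytic hydrogenolysis of the four benzyl ethers under neutral conditions; the aryl methyl ethers, the diaryl ether and the flavonol double bonds are not expected to be reduced at ambient pressure.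

## Compound list

1 | 4-fluoro-3-hydroxybenzoic acid | O=C(O)c1ccc(F)c(O)c1 | starting material
2 | benzyl 3-(benzyloxy)-4-fluorobenzoate | O=C(OCc1ccccc1)c1ccc(F)c(OCc2ccccc2)c1 | intermediate
3 | vanillin | COc1cc(C=O)ccc1O | starting material
4 | benzyl 3-(benzyloxy)-4-(4-formyl-2-methoxyphenoxy)benzoate | COc1cc(C=O)ccc1Oc1ccc(C(=O)OCc2ccccc2)cc1OCc1ccccc1 | intermediate
5 | 2,4,6-trihydroxyacetophenone | CC(=O)c1c(O)cc(O)cc1O | starting material
6 | 1-[2,4-bis(benzyloxy)-6-hydroxyphenyl]ethan-1-one | CC(=O)c1c(O)cc(OCc2ccccc2)cc1OCc1ccccc1 | intermediate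
7 | (E)-3-(benzyloxy)-4-[4-[3-[2,4-bis(benzyloxy)-6-hydroxyphenyl]-3-oxoprop-1-en-1-yl]-2-methoxyphenoxy]benzoic acid | COc1cc(/C=C/C(=O)c2c(O)cc(OCc3ccccc3)cc2OCc2ccccc2)ccc1Oc1ccc(C(=O)O)cc1OCc1ccccc1 | intermediate
8 | 3-(benzyloxy)-4-[4-[5,7-bis(benzyloxy)-4-oxo-4H-chromen-2-yl]-2-methoxyphenoxy]benzoic acid | COc1cc(-c2cc(=O)c3c(OCc4ccccc4)cc(OCc4ccccc4)cc3o2)ccc1Oc1ccc(C(=O)O)cc1OCc1ccccc1 | intermediate
9 | 2,6-dihydroxy-4-methoxyacetophenone | CC(=O)c1c(O)cc(OC)cc1O | starting material
10 | 1-[2-(benzyloxy)-6-hydroxy-4-methoxyphenyl]ethan-1-one | COc1cc(O)c(C(C)=O)c(OCc2ccccc2)c1 | intermediate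
11 | 1-[2-(benzyloxy)-6-hydroxy-4-methoxyphenyl]-2-bromoethan-1-one | COc1cc(O)c(C(=O)CBr)c(OCc2ccccc2)c1 | intermediate
12 | [2-[2-(benzyloxy)-6-hydroxy-4-methoxyphenyl]-2-oxoethyl]triphenylphosphonium bromide | COc1cc(O)c(C(=O)C[P+](c2ccccc2)(c2ccccc2)c2ccccc2)c(OCc2ccccc2)c1.[Br-] | intermediate
13 | 1-[2-(benzyloxy)-6-hydroxy-4-methoxyphenyl]-2-(triphenyl-λ5-phosphanylidene)ethan-1-one | COc1cc(O)c(C(=O)C=P(c2ccccc2)(c2ccccc2)c2ccccc2)c(OCc2ccccc2)c1 | intermediate
14 | 3-(benzyloxy)-4-[4-[5,7-bis(benzyloxy)-4-oxo-4H-chromen-2-yl]-2-methoxyphenoxy]benzoyl chloride | COc1cc(-c2cc(=O)c3c(OCc4ccccc4)cc(OCc4ccccc4)cc3o2)ccc1Oc1ccc(C(=O)Cl)cc1OCc1ccccc1 | intermediate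
15 | 3-(benzyloxy)-5-methoxy-2-[(triphenyl-λ5-phosphanylidene)acetyl]phenyl 3-(benzyloxy)-4-[4-[5,7-bis(benzyloxy)-4-oxo-4H-chromen-2-yl]-2-methoxyphenoxy]benzoate | COc1cc(OCc2ccccc2)c(C(=O)C=P(c2ccccc2)(c2ccccc2)c2ccccc2)c(OC(=O)c2ccc(Oc3ccc(-c4cc(=O)c5c(OCc6ccccc6)cc(OCc6ccccc6)cc5o4)cc3OC)c(OCc3ccccc3)c2)c1 | intermediate
16 | 5-(benzyloxy)-2-[3-(benzyloxy)-4-[4-[5,7-bis(benzyloxy)-4-oxo-4H-chromen-2-yl]-2-methoxyphenoxy]phenyl]-7-methoxy-4H-chromen-4-one | COc1cc(OCc2ccccc2)c2c(=O)cc(-c3ccc(Oc4ccc(-c5cc(=O)c6c(OCc7ccccc7)cc(OCc7ccccc7)cc6o5)cc4OC)c(OCc4ccccc4)c3)oc2c1 | intermediate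
17 | bis-epoxide of 16 with an oxirane across C2–C3 of each chromenone (each oxirane racemic; mixture of diastereomers, configuration not defined) | COc1cc(OCc2ccccc2)c2c(c1)OC1(c3ccc(Oc4ccc(C56OC5C(=O)c5c(OCc7ccccc7)cc(OCc7ccccc7)cc5O6)cc4OC)c(OCc4ccccc4)c3)OC1C2=O | intermediate
18 | 5-(benzyloxy)-2-[3-(benzyloxy)-4-[4-[5,7-bis(benzyloxy)-3-hydroxy-4-oxo-4H-chromen-2-yl]-2-methoxyphenoxy]phenyl]-3-hydroxy-7-methoxy-4H-chromen-4-one | COc1cc(OCc2ccccc2)c2c(=O)c(O)c(-c3ccc(Oc4ccc(-c5oc6cc(OCc7ccccc7)cc(OCc7ccccc7)c6c(=O)c5O)cc4OC)c(OCc4ccccc4)c3)oc2c1 | intermediate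
19 | 3,5-dihydroxy-2-[3-hydroxy-4-[2-methoxy-4-(3,5,7-trihydroxy-4-oxo-4H-chromen-2-yl)phenoxy]phenyl]-7-methoxy-4H-chromen-4-one (CNP0190193.0) | COc1cc(O)c2c(=O)c(O)c(-c3ccc(Oc4ccc(-c5oc6cc(O)cc(O)c6c(=O)c5O)cc4OC)c(O)c3)oc2c1 | target

## Step count and risk

Total: 13 steps. Longest linear sequence: 9 steps (steps 1, 2, 4, 5, 9, 10, 11, 12, 13).

**Step 11 (key step).** The most likely failure is stalling after acyl transfer to carbon. The tetrahedral intermediate can expel the ring A phenoxide, and the resulting doubly stabilised diacyl ylide may be slow to re-enter the olefination pathway, especially with the ketone twisted by its two ortho substituents. Fallback: close the same ring at O1–C2. Acetophenone 10 is acylated with 14 (Et3N, DMAP, CH2Cl2) to give the aryl ester 2-acetyl-3-(benzyloxy)-5-methoxyphenyl 3-(benzyloxy)-4-[4-[5,7-bis(benzyloxy)-4-oxo-4H-chromen-2-yl]-2-methoxyphenoxy]benzoate F3 (also described under step 10). Baker–Venkataraman rearrangement (KOtBu, THF, 0 °C) gives the 1,3-diketone F7. Mild cyclodehydration (cat. pTsOH, toluene, 80 °C) returns to the route at 16.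

**Step 10.** Acylation may occur at the ylide carbon or the enolate oxygen in place of the phenol oxygen, giving a C-aroyl ylide that cannot reach 15. Fallback: form the ester before phosphorus is present.
- Acetophenone 10 and 14 give the aryl ester F3 (Et3N, DMAP, CH2Cl2).
- Soft enolisation (TMSOTf, Et3N, CH2Cl2, 0 °C) gives the silyl enol ether F4.
- NBS (THF, −78 °C) gives the α-bromoketone F5, with the enol ether far more reactive than any arene present.
- PPh3 (toluene, rt) gives the phosphonium bromide F6, and aqueous Na2CO3 returns to the route at 15.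

**Step 12.** The two enol-ether double bonds are electron-poor and need excess oxidant and time. Incomplete conversion to mono-oxidised material and oxidation of benzylic C–H bonds are the likely losses. Fallback: directed C3 functionalisation of 16. Double C3 lithiation (LDA, THF, −78 °C) and trapping with B(OMe)3 give the bis(dimethyl boronate) F8. Oxidation in the same flask (H2O2, AcOH) returns to the route at 18.

**Step 2.** The substitution may be sluggish: the ester is a modest activator, the ortho benzyloxy group donates into the ring and the para-formyl phenoxide is a weak nucleophile. At the temperature required, ester cleavage or benzyl transfer to the phenoxide may compete. Fallback: copper-catalysed Ullmann-type ether coupling, which does not depend on arene activation. Vanillin 3 is coupled with benzyl 3-(benzyloxy)-4-iodobenzoate F1 (CuI, picolinic acid, K3PO4, DMSO, 90 °C), returning at 4. F1 is made from commercial 3-hydroxy-4-iodobenzoic acid as in step 1.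

**Step 7.** Nuclear bromination of the very electron-rich ring may compete with α-bromination. The HBr formed may cleave the ortho benzyl ether, and the product may close prematurely to the coumaranone. Fallback: bromination through the enol ether. Compound 10 is converted (TMSOTf, Et3N, CH2Cl2, 0 °C) into the bis-silyl compound [1-[2-(benzyloxy)-4-methoxy-6-(trimethylsilyloxy)phenyl]ethenyl]oxytrimethylsilane F2. NBS (THF, −78 °C) and a mildly acidic work-up that frees the phenol return to the route at 11.

## Further compounds

F1 | step 2 | benzyl 3-(benzyloxy)-4-iodobenzoate | O=C(OCc1ccccc1)c1ccc(I)c(OCc2ccccc2)c1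
F2 | step 7 | [1-[2-(benzyloxy)-4-methoxy-6-(trimethylsilyloxy)phenyl]ethenyl]oxytrimethylsilane | COc1cc(O[Si](C)(C)C)c(C(=C)O[Si](C)(C)C)c(OCc2ccccc2)c1
F3 | step 10 | 2-acetyl-3-(benzyloxy)-5-methoxyphenyl 3-(benzyloxy)-4-[4-[5,7-bis(benzyloxy)-4-oxo-4H-chromen-2-yl]-2-methoxyphenoxy]benzoate | COc1cc(OCc2ccccc2)c(C(C)=O)c(OC(=O)c2ccc(Oc3ccc(-c4cc(=O)c5c(OCc6ccccc6)cc(OCc6ccccc6)cc5o4)cc3OC)c(OCc3ccccc3)c2)c1
F4 | step 10 | 3-(benzyloxy)-5-methoxy-2-[1-(trimethylsilyloxy)ethenyl]phenyl 3-(benzyloxy)-4-[4-[5,7-bis(benzyloxy)-4-oxo-4H-chromen-2-yl]-2-methoxyphenoxy]benzoate | COc1cc(OCc2ccccc2)c(C(=C)O[Si](C)(C)C)c(OC(=O)c2ccc(Oc3ccc(-c4cc(=O)c5c(OCc6ccccc6)cc(OCc6ccccc6)cc5o4)cc3OC)c(OCc3ccccc3)c2)c1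
F5 | step 10 | 3-(benzyloxy)-2-(bromoacetyl)-5-methoxyphenyl 3-(benzyloxy)-4-[4-[5,7-bis(benzyloxy)-4-oxo-4H-chromen-2-yl]-2-methoxyphenoxy]benzoate | COc1cc(OCc2ccccc2)c(C(=O)CBr)c(OC(=O)c2ccc(Oc3ccc(-c4cc(=O)c5c(OCc6ccccc6)cc(OCc6ccccc6)cc5o4)cc3OC)c(OCc3ccccc3)c2)c1
F6 | step 10 | [2-[2-(benzyloxy)-6-[3-(benzyloxy)-4-[4-[5,7-bis(benzyloxy)-4-oxo-4H-chromen-2-yl]-2-methoxyphenoxy]benzoyloxy]-4-methoxyphenyl]-2-oxoethyl]triphenylphosphonium bromide | COc1cc(OCc2ccccc2)c(C(=O)C[P+](c2ccccc2)(c2ccccc2)c2ccccc2)c(OC(=O)c2ccc(Oc3ccc(-c4cc(=O)c5c(OCc6ccccc6)cc(OCc6ccccc6)cc5o4)cc3OC)c(OCc3ccccc3)c2)c1.[Br-]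
F7 | step 11 | 1-[2-(benzyloxy)-6-hydroxy-4-methoxyphenyl]-3-[3-(benzyloxy)-4-[4-[5,7-bis(benzyloxy)-4-oxo-4H-chromen-2-yl]-2-methoxyphenoxy]phenyl]propane-1,3-dione | COc1cc(O)c(C(=O)CC(=O)c2ccc(Oc3ccc(-c4cc(=O)c5c(OCc6ccccc6)cc(OCc6ccccc6)cc5o4)cc3OC)c(OCc3ccccc3)c2)c(OCc2ccccc2)c1
F8 | step 12 | bis(dimethyl boronate) of 16 carrying a B(OMe)2 group at C3 of each chromenone | COc1cc(OCc2ccccc2)c2c(=O)c(B(OC)OC)c(-c3ccc(Oc4ccc(-c5oc6cc(OCc7ccccc7)cc(OCc7ccccc7)c6c(=O)c5B(OC)OC)cc4OC)c(OCc4ccccc4)c3)oc2c1
A1 | alternative 1 | 1-(4-bromo-2-methoxyphenoxy)propan-2-one | CC(=O)COc1ccc(Br)cc1OC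
A2 | alternative 1 | ethyl 2-oxobut-3-enoate | CCOC(=O)C(=O)C=C
A3 | alternative 1 | ethyl 4-(4-bromo-2-methoxyphenoxy)-3-oxocyclohex-1-ene-1-carboxylate | CCOC(=O)C1=CC(=O)C(Oc2ccc(Br)cc2OC)CC1
A4 | alternative 1 | ethyl 4-(4-bromo-2-methoxyphenoxy)-3-hydroxybenzoate | CCOC(=O)c1ccc(Oc2ccc(Br)cc2OC)c(O)c1
A5 | alternative 2 | 2-[1-[4-(4-bromo-2-benzyloxyphenoxy)-3-methoxyphenyl]-2-oxoethoxy]-4,6-bis(benzyloxy)benzaldehyde | O=CC(Oc1cc(OCc2ccccc2)cc(OCc2ccccc2)c1C=O)c1ccc(Oc2ccc(Br)cc2OCc2ccccc2)c(OC)c1
A6 | alternative 2 | 5,7-bis(benzyloxy)-2-[4-(4-bromo-2-benzyloxyphenoxy)-3-methoxyphenyl]-3-hydroxychroman-4-one | O=C1c2c(OCc3ccccc3)cc(OCc3ccccc3)cc2OC(c2ccc(Oc3ccc(Br)cc3OCc3ccccc3)c(OC)c2)C1O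
A7 | alternative 3 | 5-(benzyloxy)-6-[3-(benzyloxy)-4-[4-(1,3-dioxolan-2-yl)-2-methoxyphenoxy]phenyl]-2-(diazoacetyl)-4H-pyran-4-one | [N-]=[N+]=CC(=O)c1cc(=O)c(OCc2ccccc2)c(-c2ccc(Oc3ccc(C4OCCO4)cc3OC)c(OCc3ccccc3)c2)o1
A8 | alternative 3 | methoxyacetylene | COC#C
A9 | alternative 3 | 3-(benzyloxy)-2-[3-(benzyloxy)-4-[4-(1,3-dioxolan-2-yl)-2-methoxyphenoxy]phenyl]-5-hydroxy-7-methoxy-4H-chromen-4-one | COc1cc(O)c2c(=O)c(OCc3ccccc3)c(-c3ccc(Oc4ccc(C5OCCO5)cc4OC)c(OCc4ccccc4)c3)oc2c1
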